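**Plan**
- Retrosynthesis cuts C6–C8 (ring B) first, then the lactone O–C10 bond together with the C1=C2 alkene, then C9–C10 between a ring A cyclohexenylboronate and a bicyclo[3.2.1]octenone (rings C/D); C6 is inserted by a one-carbon homologation.
- Forward: ring A piece from cis-tetrahydrophthalic anhydride, ring C from estragole, ring D by palladium cycloalkenylation, union by rhodium conjugate addition, lactone by iodolactonisation/elimination, ring B last by rhodium carbenoid C–H insertion.
- Enabling feature: the bridgehead C8–H of the bicyclo[3.2.1]octane (rings C/D) lies 1,5 to C6 through C5–C10–C9 and is the only tertiary C–H in reach; C5 is the one-carbon bridge of the lactone bicycle and holds C6 on the lactone side.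
- Stereochemistry: C4/C5 from alkaloid desymmetrisation of the meso anhydride and anti methylation; C3 from the SeO2 ene reaction; C8/C13 from chiral-base desymmetrisation of 4-allylcyclohexanone; C9 from exo-face conjugate addition; C10 from lactonisation; C12 from hydride delivery anti to ring A; C6 and quaternary C8 from the insertion.

Key step: step 21

Remark: positions are named with gibberellane numbering (C1–C19, no C20); the SMILES strings are authoritative for configuration, and the 12-hydroxyl of the target is the epimer cis to C10 on ring C.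

**Step 1**
Reactants: 1 estragole
Product: 3 4-(prop-2-enyl)cyclohex-2-en-1-one (racemic), via enol ether 2 (not isolated)
Conditions: Li, NH3(l), t-BuOH, THF, −78 to −33 °C; then 2 M HCl, THF, 20 °C
Reagents that add atoms: water, O
Why: Birch reduction of the anisole ring spares the isolated allyl alkene, and aqueous acid hydrolysis of the enol ether with migration of the ring alkene into conjugation should give the 4-substituted cyclohexenone.

**Step 2**
Reactants: 3 4-(prop-2-enyl)cyclohex-2-en-1-one
Product: 4 4-(prop-2-enyl)cyclohexan-1-one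
Conditions: LiBH(s-Bu)3, THF, −78 °C; AcOH quench
Reagents that add atoms: none
Why: the hindered borohydride should reduce the β-unsubstituted cyclohexenone in the 1,4 sense and leave the terminal alkene untouched, which removes the stereocentre and gives an achiral ketone for desymmetrisation.

**Step 3**
Reactants: 4 4-(prop-2-enyl)cyclohexan-1-one
Product: 6 (4R)-2-hydroxy-4-(prop-2-enyl)cyclohexan-1-one (both C2 epimers), via lithium enolate 5 (not isolated)
Conditions: lithium bis[(R)-1-phenylethyl]amide (sense assigned by analogy with 4-tert-butylcyclohexanone; the (S,S)-amide would give ent-6), LiCl, THF, −78 °C; then (camphorsulfonyl)oxaziridine, −78 to −40 °C; AcOH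
Reagents that add atoms: (camphorsulfonyl)oxaziridine, CC1(C)C2CCC13CS(=O)(=O)N4OC34C2
Why: enantiotopic-proton-selective deprotonation by the chiral lithium amide (ketone desymmetrisation) fixes the future C8 centre, and oxaziridine oxidation of the enolate puts oxygen on the future C13, whose own configuration is erased in step 4.

**Step 4**
Reactants: 6 (4R)-2-hydroxy-4-(prop-2-enyl)cyclohexan-1-one
Product: 7 (4R)-4-(prop-2-enyl)-1,2-bis(triethylsilyloxy)cyclohex-1-ene
Conditions: Et3SiOTf (2.4 equiv), Et3N, CH2Cl2, 0 to 20 °C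
Reagents that add atoms: triethylsilyl triflate, CC[Si](CC)(CC)OS(=O)(=O)C(F)(F)F
Why: O-silylation and soft enolisation toward the oxygen-bearing carbon should give the tetrasubstituted enediol bis-silyl ether, as acyloins do, so that only C12 and C13 are nucleophilic.

**Step 5**
Reactants: 7 (4R)-4-(prop-2-enyl)-1,2-bis(triethylsilyloxy)cyclohex-1-ene
Product: 8 (1S,5R)-7-methylidene-1-(triethylsilyloxy)bicyclo[3.2.1]octan-2-one (rings C/D: C13–OSiEt3, C12=O, C16=C17)
Conditions: Pd(OAc)2 (10 mol %), O2 (1 atm), DMSO, 45 °C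
Reagents that add atoms: none
Why: Proposed new method: transmetallation of the enediol bis-silyl ether to a divalent palladium enolate, 5-exo insertion of the tethered terminal alkene at C13 and β-hydride elimination from C16 should give the exocyclic methylene with O13 on the new quaternary bridgehead (configuration dictated by the bridge), the closest known reaction being the Pd(OAc)2-promoted cycloalkenylation of simple silyl enol ethers of 4-allylcyclohexanones to bicyclo[3.2.1]octanones, with 5-exo closure at C13 expected to outrun 6-exo closure at C12.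

**Step 6**
Reactants: 8 (1S,5R)-7-methylidene-1-(triethylsilyloxy)bicyclo[3.2.1]octan-2-one
Product: 9 (1S,5R)-7-methylidene-1-(triethylsilyloxy)bicyclo[3.2.1]oct-3-en-2-one
Conditions: IBX, 4-methoxypyridine N-oxide, DMSO, 25 °C
Reagents that add atoms: none
Why: IBX dehydrogenation can only proceed through C11, the sole enolisable position, and so should give the C9=C11 enone regiospecifically.

**Step 7**
Reactants: 10 cis-cyclohex-4-ene-1,2-dicarboxylic anhydride
Product: 11 (1S,6R)-6-{[2-(trimethylsilyl)ethoxy]carbonyl}cyclohex-3-ene-1-carboxylic acid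
Conditions: quinine (1.1 equiv; quinidine gives ent-11), Me3SiCH2CH2OH (3 equiv), toluene, −55 °C
Reagents that add atoms: 2-(trimethylsilyl)ethanol, C[Si](C)(C)CCO
Why: cinchona-alkaloid-mediated alcoholysis of the meso anhydride distinguishes the enantiotopic carbonyl groups and sets the absolute configuration of the future C4 and C5 while differentiating C19 (ester) from the C5 carboxyl.

**Step 8**
Reactants: 11 (1S,6R)-6-{[2-(trimethylsilyl)ethoxy]carbonyl}cyclohex-3-ene-1-carboxylic acid
Product: 13 (1S,6R)-6-methyl-6-{[2-(trimethylsilyl)ethoxy]carbonyl}cyclohex-3-ene-1-carboxylic acid, via dianion 12 (not isolated)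
Conditions: LiN(i-Pr)2 (2.2 equiv), THF, −78 to −20 °C; MeI; then 1 M HCl
Reagents that add atoms: iodomethane, CI
Why: the carboxylate/ester-enolate dianion is alkylated on the face anti to the neighbouring carboxylate, which creates the C4 quaternary centre with methyl trans to the C5 carboxyl and keeps C19 cis to it.

**Step 9**
Reactants: 13 (1S,6R)-6-methyl-6-{[2-(trimethylsilyl)ethoxy]carbonyl}cyclohex-3-ene-1-carboxylic acid
Product: 16 2-(trimethylsilyl)ethyl (1R,6R)-6-(2-methoxy-2-oxoethyl)-1-methylcyclohex-3-ene-1-carboxylate, via acid chloride 14 (not isolated), via diazoketone 15 (not isolated)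
Conditions: (COCl)2, cat. DMF, CH2Cl2, 0 °C; CH2N2, Et2O, 0 °C; then PhCO2Ag (10 mol %), Et3N, MeOH, 20 °C
Reagents that add atoms: diazomethane, C=[N+]=[N-]; methanol, CO
Why: Arndt–Eistert homologation inserts C6 between C5 and the carboxyl carbon (now C7), the Wolff rearrangement proceeding with retention at the migrating C5.

**Step 10**
Reactants: 16 2-(trimethylsilyl)ethyl (1R,6R)-6-(2-methoxy-2-oxoethyl)-1-methylcyclohex-3-ene-1-carboxylate
Product: 17 ring A allylic alcohol, 2-(trimethylsilyl)ethyl 2-hydroxy-6-(2-methoxy-2-oxoethyl)-1-methylcyclohex-3-ene-1-carboxylate (3β-OH cis to the methyl, C1=C2 retained)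
Conditions: SeO2 (0.5 equiv), t-BuOOH, CH2Cl2, 20 °C
Reagents that add atoms: tert-butyl hydroperoxide, CC(C)(C)OO
Why: in the half-chair with the C19 ester axial, the ene reaction/[2,3]-shift of the Riley oxidation should occur on the face anti to that ester, taking the axial hydrogen of C3 and returning oxygen to C3 on the same β face without allylic transposition.

**Step 11**
Reactants: 17 ring A allylic alcohol
Product: 18 3-O-triethylsilyl ether of 17
Conditions: Et3SiCl, imidazole, DMF, 20 °C
Reagents that add atoms: chlorotriethylsilane, CC[Si](Cl)(CC)CC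
Why: silylation protects the allylic alcohol from the oxidant of step 12.

**Step 12**
Reactants: 18 3-O-triethylsilyl ether
Product: 19 ring A enone, 2-(trimethylsilyl)ethyl 6-(2-methoxy-2-oxoethyl)-1-methyl-5-oxo-2-(triethylsilyloxy)cyclohex-3-ene-1-carboxylate (C10=O, C1=C2, 3β-OSiEt3)
Conditions: Pd(OH)2/C (5 mol %), t-BuOOH, K2CO3 (0.25 equiv), CH2Cl2, 4 °C
Reagents that add atoms: tert-butyl hydroperoxide, CC(C)(C)OO
Why: palladium/hydroperoxide allylic oxidation should convert the only remaining allylic methylene, C10, into the ketone, the silyloxy-bearing C3 being tertiary and shielded by the quaternary C4.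

**Step 13**
Reactants: 19 ring A enone
Product: 21 ring A alkenyl triflate (C10–OTf, C10=C1, C2 saturated), via lithium enolate 20 (not isolated)
Conditions: LiBH(s-Bu)3, THF, −78 °C; then N-(5-chloropyridin-2-yl)bis(trifluoromethanesulfonyl)imide, −78 to 0 °C; AcOH
Reagents that add atoms: N-(5-chloropyridin-2-yl)bis(trifluoromethanesulfonyl)imide, O=S(=O)(N(c1ccc(Cl)cn1)S(=O)(=O)C(F)(F)F)C(F)(F)F
Why: conjugate hydride addition at C2 generates the C10 enolate regiospecifically, and O-triflation traps it as the C10=C1 alkenyl triflate.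

**Step 14**
Reactants: 21 ring A alkenyl triflate
Product: 22 ring A alkenyl pinacolboronate (boron on C10)
Conditions: B2pin2, PdCl2(PPh3)2 (3 mol %), PPh3, KOPh, toluene, 50 °C
Reagents that add atoms: bis(pinacolato)diboron, CC1(C)OB(OC1(C)C)B1OC(C)(C)C(C)(C)O1
Why: Miyaura borylation of the alkenyl triflate gives an ester-tolerant C10 nucleophile.

**Step 15**
Reactants: 9 (1S,5R)-7-methylidene-1-(triethylsilyloxy)bicyclo[3.2.1]oct-3-en-2-one; 22 ring A alkenyl pinacolboronate
Product: 23 coupled ketone (C9–C10 bond, C12=O, C10=C1)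
Conditions: [Rh(OH)(cod)]2 (3 mol %), dioxane–H2O 10:1, 40 °C
Reagents that add atoms: none
Why: in the Hayashi–Miyaura conjugate addition the alkenylrhodium should add to C9 from the face of the one-carbon bridge C14, anti to the C15–C16 bridge, which places C10 axial on ring C as in the target.

**Step 16**
Reactants: 23 coupled ketone
Product: 24 seco acid (C19 acid, 3-OH and 13-OH free, C7 methyl ester)
Conditions: Bu4NF (4 equiv), AcOH (3 equiv), THF, 0 to 20 °C
Reagents that add atoms: none
Why: fluoride fragments the 2-(trimethylsilyl)ethyl ester to the C19 carboxylate and removes both triethylsilyl ethers, while the C7 methyl ester survives the buffered medium.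

**Step 17**
Reactants: 24 seco acid
Product: 26 19,10-lactone with C1=C2 (3β-OH, 12-ketone, 13-OH, ring B still open), via iodolactone 25 (not isolated)
Conditions: I2, NaHCO3, CH2Cl2–H2O, 0 °C; then DBU, THF, 50 °C
Reagents that add atoms: none
Why: iodolactonisation puts the carboxylate oxygen on the tertiary C10 necessarily cis to C19 (fixing C10) with iodine anti at C1, and base-induced anti elimination of HI toward C2 then gives the C1=C2 alkene, as is usual in gibberellin ring A chemistry.

**Step 18**
Reactants: 26 lactone ketone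
Product: 27 triol (3β-OH, 13-OH, 12-OH cis to C10)
Conditions: NaBH4, MeOH, −40 °C
Reagents that add atoms: none
Why: the axial C9–C10 bond carrying the lactone bicycle shields the 1,3-diaxial face of the C12 ketone, so hydride should enter from the other face and give the axial alcohol cis to C10, with lactone and ester untouched.

**Step 19**
Reactants: 27 triol
Product: 28 3,12,13-tris(triethylsilyl) ether
Conditions: Et3SiOTf (4.5 equiv), 2,6-lutidine, CH2Cl2, −40 to 0 °C
Reagents that add atoms: triethylsilyl triflate, CC[Si](CC)(CC)OS(=O)(=O)C(F)(F)F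
Why: silylation removes all O–H bonds before the carbenoid step, and the 12-silyloxy group deactivates the neighbouring C11–H bonds.

**Step 20**
Reactants: 28 tris(triethylsilyl) ether
Product: 31 α-diazo ester (diazo group on C6), via lithium enolate 29 (not isolated), via trifluoroacetyl ester 30 (not isolated)
Conditions: LiN(SiMe3)2, THF, −78 °C; CF3CO2CH2CF3; then MsN3, Et3N, H2O, MeCN, 20 °C; aq. NH4Cl
Reagents that add atoms: methanesulfonyl azide, CS(=O)(=O)N=[N+]=[N-]
Why: C6 is the only enolisable position, so trifluoroacetylation followed by deacylative (Regitz-type) diazo transfer should give the α-alkyl-α-diazo ester.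

**Step 21**
Reactants: 31 α-diazo ester
Product: 32 tris(triethylsilyl) ether methyl ester of the target (ring B closed, C6–C8 bond)
Conditions: Rh2(O2CCMe3)4 (1 mol %), CH2Cl2, slow addition, −40 to 20 °C
Reagents that add atoms: none
Why: Loss of N2 gives an electrophilic dirhodium carbenoid at C6, which inserts in a concerted three-centre fashion into the bridgehead C8–H bond reached through C5–C10–C9. The closest known reaction type is the rhodium-carboxylate-mediated 1,5 C–H insertion of α-alkyl-α-diazo esters into tertiary C–H bonds to give cyclopentanecarboxylates. Ring B is closed as a five-membered ring by 1,5-insertion through a six-membered transition state. C8 becomes quaternary with retention, its configuration being fixed by the bicyclo[3.2.1]octane, and C6 is set by the carbenoid rotamer that keeps the ester away from ring C, expected to be also the more stable epimer (ester trans to C4 on ring B). The step needs insertion at C8–H to win over 1,2-hydride migration from C5–H and over insertion at C11–H: the bulky pivalate ligands and low temperature disfavour hydride migration, C8–H is the only tertiary C–H in reach, and C11–H is deactivated by the 12-silyloxy group. The alkenes are out of reach (C1=C2 lies on the other bridge of the lactone bicycle, C16=C17 would need a seven-membered approach) and no O–H bond is left.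

**Step 22**
Reactants: 32 pentacyclic methyl ester
Product: 33 tris(triethylsilyl) ether of the target acid
Conditions: n-PrSLi, HMPA, 20 °C; then dilute HCl to pH 3
Reagents that add atoms: none
Why: thiolate cleaves the methyl ester by SN2 attack at the methyl carbon, which avoids hydroxide and thereby the base-induced isomerisation of the allylic lactone.

**Step 23**
Reactants: 33 tris(triethylsilyl) ether acid
Product: 34 the target gibberellin (3β,12,13-trihydroxy 1,16-diene 7-oic acid 19,10-lactone of the 20-norgibberellane skeleton, 12-OH cis to C10 on ring C)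
Conditions: HF·pyridine, pyridine, THF, 0 to 20 °C
Reagents that add atoms: none
Why: buffered fluoride removes the three silyl ethers without the strong acid or base that would rearrange the 13-hydroxy-16-ene or the allylic lactone.

**Compound list**
1 | estragole, 1-methoxy-4-(prop-2-enyl)benzene | COc1ccc(CC=C)cc1 | starting material
2 | 1-methoxy-4-(prop-2-enyl)cyclohexa-1,4-diene | COC1=CCC(CC=C)=CC1 | intermediate
3 | 4-(prop-2-enyl)cyclohex-2-en-1-one (racemic) | O=C1C=CC(CC=C)CC1 | intermediate
4 | 4-(prop-2-enyl)cyclohexan-1-one | O=C1CCC(CC=C)CC1 | intermediate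
5 | lithium (4R)-4-(prop-2-enyl)cyclohex-1-en-1-olate | [Li+].[O-]C1=CC[C@@H](CC=C)CC1 | intermediate
6 | (4R)-2-hydroxy-4-(prop-2-enyl)cyclohexan-1-one (C2 epimers) | C=CC[C@@H]1CC(O)C(=O)CC1 | intermediate
7 | (4R)-4-(prop-2-enyl)-1,2-bis(triethylsilyloxy)cyclohex-1-ene | C=CC[C@@H]1CC(O[Si](CC)(CC)CC)=C(O[Si](CC)(CC)CC)CC1 | intermediate
8 | (1S,5R)-7-methylidene-1-(triethylsilyloxy)bicyclo[3.2.1]octan-2-one | C=C1C[C@@H]2C[C@@]1(O[Si](CC)(CC)CC)C(=O)CC2 | intermediate
9 | (1S,5R)-7-methylidene-1-(triethylsilyloxy)bicyclo[3.2.1]oct-3-en-2-one | C=C1C[C@@H]2C[C@@]1(O[Si](CC)(CC)CC)C(=O)C=C2 | intermediate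
10 | cis-cyclohex-4-ene-1,2-dicarboxylic anhydride (meso) | C1C=CC[C@H]2[C@@H]1C(=O)OC2=O | starting material
11 | (1S,6R)-6-{[2-(trimethylsilyl)ethoxy]carbonyl}cyclohex-3-ene-1-carboxylic acid | OC(=O)[C@H]1CC=CC[C@H]1C(=O)OCC[Si](C)(C)C | intermediate
12 | dilithium carboxylate ester-enolate of 11 | [Li+].[Li+].[O-]C(=O)[C@H]1CC=CCC1=C([O-])OCC[Si](C)(C)C | intermediate
13 | (1S,6R)-6-methyl-6-{[2-(trimethylsilyl)ethoxy]carbonyl}cyclohex-3-ene-1-carboxylic acid | OC(=O)[C@H]1CC=CC[C@@]1(C)C(=O)OCC[Si](C)(C)C | intermediate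
14 | acid chloride of 13 | ClC(=O)[C@H]1CC=CC[C@@]1(C)C(=O)OCC[Si](C)(C)C | intermediate
15 | diazoketone from 14 | [N-]=[N+]=CC(=O)[C@H]1CC=CC[C@@]1(C)C(=O)OCC[Si](C)(C)C | intermediate
16 | 2-(trimethylsilyl)ethyl (1R,6R)-6-(2-methoxy-2-oxoethyl)-1-methylcyclohex-3-ene-1-carboxylate | COC(=O)C[C@H]1CC=CC[C@@]1(C)C(=O)OCC[Si](C)(C)C | intermediate
17 | ring A allylic alcohol (3β-OH, C1=C2) | COC(=O)C[C@H]1CC=C[C@H](O)[C@@]1(C)C(=O)OCC[Si](C)(C)C | intermediate
18 | 3-O-triethylsilyl ether of 17 | COC(=O)C[C@H]1CC=C[C@H](O[Si](CC)(CC)CC)[C@@]1(C)C(=O)OCC[Si](C)(C)C | intermediate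
19 | ring A enone (C10=O, C1=C2, 3β-OSiEt3) | COC(=O)C[C@H]1C(=O)C=C[C@H](O[Si](CC)(CC)CC)[C@@]1(C)C(=O)OCC[Si](C)(C)C | intermediate
20 | lithium C10 enolate from 19 | [Li+].COC(=O)C[C@H]1C([O-])=CC[C@H](O[Si](CC)(CC)CC)[C@@]1(C)C(=O)OCC[Si](C)(C)C | intermediate
21 | ring A alkenyl triflate (C10–OTf, C10=C1) | COC(=O)C[C@H]1C(OS(=O)(=O)C(F)(F)F)=CC[C@H](O[Si](CC)(CC)CC)[C@@]1(C)C(=O)OCC[Si](C)(C)C | intermediate
22 | ring A alkenyl pinacolboronate (boron on C10) | COC(=O)C[C@H]1C(B2OC(C)(C)C(C)(C)O2)=CC[C@H](O[Si](CC)(CC)CC)[C@@]1(C)C(=O)OCC[Si](C)(C)C | intermediate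
23 | coupled ketone (C9–C10 bond; C12=O; C10=C1) | C=C1C[C@@H]2C[C@@]1(O[Si](CC)(CC)CC)C(=O)C[C@H]2C1=CC[C@H](O[Si](CC)(CC)CC)[C@@](C)(C(=O)OCC[Si](C)(C)C)[C@H]1CC(=O)OC | intermediate
24 | seco acid (C19 acid; 3-OH, 13-OH free) | C=C1C[C@@H]2C[C@@]1(O)C(=O)C[C@H]2C1=CC[C@H](O)[C@@](C)(C(O)=O)[C@H]1CC(=O)OC | intermediate
25 | 1β-iodo-19,10-lactone | C=C1C[C@@H]2C[C@@]1(O)C(=O)C[C@H]2[C@@]12[C@H](I)C[C@H](O)[C@@](C)(C(=O)O1)[C@H]2CC(=O)OC | intermediate
26 | 19,10-lactone with C1=C2 (12-ketone; ring B open) | C=C1C[C@@H]2C[C@@]1(O)C(=O)C[C@H]2[C@@]12C=C[C@H](O)[C@@](C)(C(=O)O1)[C@H]2CC(=O)OC | intermediate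
27 | triol (3β,12,13-OH; ring B open) | C=C1C[C@@H]2C[C@@]1(O)[C@@H](O)C[C@H]2[C@@]12C=C[C@H](O)[C@@](C)(C(=O)O1)[C@H]2CC(=O)OC | intermediate
28 | 3,12,13-tris(triethylsilyl) ether of 27 | C=C1C[C@@H]2C[C@@]1(O[Si](CC)(CC)CC)[C@@H](O[Si](CC)(CC)CC)C[C@H]2[C@@]12C=C[C@H](O[Si](CC)(CC)CC)[C@@](C)(C(=O)O1)[C@H]2CC(=O)OC | intermediate
29 | lithium ester enolate of 28 | [Li+].C=C1C[C@@H]2C[C@@]1(O[Si](CC)(CC)CC)[C@@H](O[Si](CC)(CC)CC)C[C@H]2[C@@]12C=C[C@H](O[Si](CC)(CC)CC)[C@@](C)(C(=O)O1)[C@H]2C=C([O-])OC | intermediate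
30 | C6-trifluoroacetyl ester (C6 epimers) | C=C1C[C@@H]2C[C@@]1(O[Si](CC)(CC)CC)[C@@H](O[Si](CC)(CC)CC)C[C@H]2[C@@]12C=C[C@H](O[Si](CC)(CC)CC)[C@@](C)(C(=O)O1)[C@H]2C(C(=O)C(F)(F)F)C(=O)OC | intermediate
31 | α-diazo ester (diazo on C6) | C=C1C[C@@H]2C[C@@]1(O[Si](CC)(CC)CC)[C@@H](O[Si](CC)(CC)CC)C[C@H]2[C@@]12C=C[C@H](O[Si](CC)(CC)CC)[C@@](C)(C(=O)O1)[C@H]2C(=[N+]=[N-])C(=O)OC | intermediate
32 | methyl ester 3,12,13-tris(triethylsilyl) ether of the target gibberellin | C=C1C[C@]23C[C@@]1(O[Si](CC)(CC)CC)[C@@H](O[Si](CC)(CC)CC)C[C@H]2[C@@]12C=C[C@H](O[Si](CC)(CC)CC)[C@@](C)(C(=O)O1)[C@H]2[C@@H]3C(=O)OC | intermediate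
33 | 3,12,13-tris(triethylsilyl) ether of the target gibberellin | C=C1C[C@]23C[C@@]1(O[Si](CC)(CC)CC)[C@@H](O[Si](CC)(CC)CC)C[C@H]2[C@@]12C=C[C@H](O[Si](CC)(CC)CC)[C@@](C)(C(=O)O1)[C@H]2[C@@H]3C(=O)O | intermediate
34 | the target gibberellin (3β,12,13-trihydroxy 1,16-diene 7-oic acid 19,10-lactone of the 20-norgibberellane skeleton; 12-OH cis to C10 on ring C) | C=C1C[C@]23C[C@@]1(O)[C@@H](O)C[C@H]2[C@@]12C=C[C@H](O)[C@@](C)(C(=O)O1)[C@H]2[C@@H]3C(=O)O | target

**Totals**
Total step count: 23. Longest linear sequence: 17 steps (steps 7–14, then 15–23).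

**Steps most likely to fail**

Step 5 (bears the label). What may go wrong: closure through the other enol carbon in the six-membered mode, or plain dehydrosilylation of the enediol ether to the diosphenol without alkene insertion. Fallback with known chemistry, setting out from 4 and returning at 8: bromine in CH2Cl2 at −78 °C adds to the terminal alkene to give 4-(2,3-dibromopropyl)cyclohexan-1-one F1. DBU in DMF removes HBr to give 4-(2-bromoprop-2-enyl)cyclohexan-1-one F2. The chiral lithium amide of step 3 gives the lithium enolate F3, which the oxaziridine oxidises to 2-hydroxy-4-(2-bromoprop-2-enyl)cyclohexan-1-one F4. The triacetoxy periodinane (DMP) gives 4-(2-bromoprop-2-enyl)cyclohexane-1,2-dione F5. CrCl2 with catalytic NiCl2 in DMF (Nozaki–Hiyama–Kishi reaction) adds the alkenylchromium to the C13 carbonyl in the 5-exo mode to give (1S,5R)-1-hydroxy-7-methylidenebicyclo[3.2.1]octan-2-one F6. Et3SiOTf/2,6-lutidine then gives 8.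

Step 21 (key step). What may go wrong: 1,2-hydride migration from C5 to the carbenoid carbon giving the alkylidene ester, or insertion into C11–H. Fallback that changes the precursor and the bond-forming mechanism, setting out from 28 and returning at 32: enolate 29 is oxidised with (camphorsulfonyl)oxaziridine to the C6-hydroxy ester F11. DMP gives the α-keto ester F12, and TsNHNH2 in MeOH gives the N-tosylhydrazone F13. Cs2CO3 and cobalt tetraphenylporphyrin Co(TPP) (divalent cobalt) in dioxane at 60 °C release 31 slowly and turn it into a cobalt-bound carbene radical. This radical abstracts the C8 hydrogen atom (1,5-hydrogen-atom transfer) and closes ring B by radical substitution, a stepwise path in which hydride migration does not compete in the same way.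

Step 10. What may go wrong: poor site selectivity between the two allylic methylenes (C3 and C10), poor face selectivity, or over-oxidation. Fallback, setting out from 16 and returning at 19: bromine gives the trans-1,2-dibromide F7. DBU in toluene at 80 °C removes two HBr to give the cyclohexa-1,3-diene F8. Singlet oxygen (O2, light, tetraphenylporphyrin) adds on the face anti to the axial C19 ester to give the endoperoxide F9. Et3N removes the less hindered C10 hydrogen (Kornblum–DeLaMare rearrangement) to give the 3β-hydroxy C10 enone F10. Et3SiCl/imidazole then gives 19.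

**Further compounds**
F1 | step 5 | 4-(2,3-dibromopropyl)cyclohexan-1-one | O=C1CCC(CC(Br)CBr)CC1
F2 | step 5 | 4-(2-bromoprop-2-enyl)cyclohexan-1-one | O=C1CCC(CC(Br)=C)CC1
F3 | step 5 | lithium enolate of F2 (configuration as in 5) | [Li+].[O-]C1=CC[C@@H](CC(Br)=C)CC1
F4 | step 5 | 2-hydroxy-4-(2-bromoprop-2-enyl)cyclohexan-1-one (configuration as in 6) | C=C(Br)C[C@@H]1CC(O)C(=O)CC1
F5 | step 5 | 4-(2-bromoprop-2-enyl)cyclohexane-1,2-dione | C=C(Br)C[C@@H]1CC(=O)C(=O)CC1
F6 | step 5 | (1S,5R)-1-hydroxy-7-methylidenebicyclo[3.2.1]octan-2-one | C=C1C[C@@H]2C[C@@]1(O)C(=O)CC2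
F7 | step 10 | trans-1,2-dibromide of 16 | COC(=O)C[C@H]1CC(Br)C(Br)C[C@@]1(C)C(=O)OCC[Si](C)(C)C
F8 | step 10 | ring A cyclohexa-1,3-diene | COC(=O)C[C@H]1C=CC=C[C@@]1(C)C(=O)OCC[Si](C)(C)C
F9 | step 10 | 3,10-endoperoxide (β face) | COC(=O)C[C@H]1[C@H]2C=C[C@H](OO2)[C@@]1(C)C(=O)OCC[Si](C)(C)C
F10 | step 10 | 3β-hydroxy C10 enone | COC(=O)C[C@H]1C(=O)C=C[C@H](O)[C@@]1(C)C(=O)OCC[Si](C)(C)C
F11 | step 21 | C6-hydroxy ester of 28 (C6 epimers) | C=C1C[C@@H]2C[C@@]1(O[Si](CC)(CC)CC)[C@@H](O[Si](CC)(CC)CC)C[C@H]2[C@@]12C=C[C@H](O[Si](CC)(CC)CC)[C@@](C)(C(=O)O1)[C@H]2C(O)C(=O)OC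
F12 | step 21 | C6 α-keto ester | C=C1C[C@@H]2C[C@@]1(O[Si](CC)(CC)CC)[C@@H](O[Si](CC)(CC)CC)C[C@H]2[C@@]12C=C[C@H](O[Si](CC)(CC)CC)[C@@](C)(C(=O)O1)[C@H]2C(=O)C(=O)OC
F13 | step 21 | N-tosylhydrazone of F12 | C=C1C[C@@H]2C[C@@]1(O[Si](CC)(CC)CC)[C@@H](O[Si](CC)(CC)CC)C[C@H]2[C@@]12C=C[C@H](O[Si](CC)(CC)CC)[C@@](C)(C(=O)O1)[C@H]2C(=NNS(=O)(=O)c1ccc(C)cc1)C(=O)OC
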